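Cuts (neolignan numbering: C7 is the carbinol on ring A, C8 carries the ring B aryloxy group, C9 is the CH2OH). C9–OH is traced back to an E-propenyl group. The C7–C8 bond is then cut as a retro-[2,3]-Wittig shift, followed by the vinylic C8–O(ring B) bond and last the benzylic C7–O bond.
Enabling feature: C7–OH and C8–OAr are neighbouring oxygenated stereocentres, and C8 carries only the one-carbon stub C9. This is the homoallylic 1,2-diol monoether pattern that a ring A benzyl ether of a γ-(ring B-oxy)allyl alcohol gives on rearrangement.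
Forward: no ring is built, since rings A and B come from vanillin and syringaldehyde. The chain is joined at O7–C(allyl) first (imidate etherification of (S)-but-3-yn-2-ol), then at C8–O (CuI coupling of a Z-vinyl iodide with the ring B phenol), then at C7–C8 (rearrangement). Alkene cleavage, reduction and desilylation finish the route.
Stereochemistry: the only purchased stereocentre is that of (S)-but-3-yn-2-ol. Together with the Z geometry from cis-reduction of an iodoalkyne, it is relayed to 8S by suprafacial 1,3-chirality transfer. 7S follows from the exo-aryl envelope (syn = threo).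

Key step: step 10

Remark: the target SMILES decodes as (7S,8S), the threo (syn) isomer, and all descriptors below rest on that reading. TIPS = triisopropylsilyl, TES = triethylsilyl.

Step 1
Reactants: 1 vanillin (4-hydroxy-3-methoxybenzaldehyde)
Product: 2 3-methoxy-4-(triisopropylsilyloxy)benzaldehyde
Conditions: TIPSCl, imidazole, DMF, rt
Reagents that add atoms: TIPSCl, CC(C)[Si](Cl)(C(C)C)C(C)C
Why: Imidazole-promoted O-silylation of a phenol, chosen because the TIPS ether should survive hydride, carbonate and alkyllithium, screens the adjacent ring position and leaves with fluoride at the end.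

Step 2
Reactants: 2 3-methoxy-4-(triisopropylsilyloxy)benzaldehyde
Product: 3 [3-methoxy-4-(triisopropylsilyloxy)phenyl]methanol
Conditions: NaBH4, MeOH, 0 °C
Reagents that add atoms: none
Why: Borohydride reduction of an aromatic aldehyde, to which the aryl silyl ether is inert at 0 °C.

Step 3
Reactants: 3 [3-methoxy-4-(triisopropylsilyloxy)phenyl]methanol
Product: 4 3-methoxy-4-(triisopropylsilyloxy)benzyl 2,2,2-trichloroacetimidate
Conditions: Cl3CCN, DBU (cat.), CH2Cl2, 0 °C
Reagents that add atoms: trichloroacetonitrile, N#CC(Cl)(Cl)Cl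
Why: Base-catalysed addition of the alcohol to the nitrile (trichloroacetimidate formation) gives a storable benzyl donor in place of the labile electron-rich benzyl bromide.

Step 4
Reactants: 4 3-methoxy-4-(triisopropylsilyloxy)benzyl 2,2,2-trichloroacetimidate; 5 (S)-but-3-yn-2-ol
Product: 6 (S)-but-3-yn-2-yl 3-methoxy-4-(triisopropylsilyloxy)benzyl ether
Conditions: camphorsulfonic acid (cat.), CH2Cl2, 0 °C to rt
Reagents that add atoms: none
Why: Acid-catalysed trichloroacetimidate benzylation, in which the oxygen of 5 captures the stabilised ring A benzyl cation equivalent, so that no bond at the carbinol carbon is touched (S retained) and no alkoxide is present that could strip the aryl silyl ether.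

Step 5
Reactants: 6 (S)-but-3-yn-2-yl 3-methoxy-4-(triisopropylsilyloxy)benzyl ether
Product: 7 (S)-4-iodobut-3-yn-2-yl 3-methoxy-4-(triisopropylsilyloxy)benzyl ether
Conditions: NIS, AgNO3 (cat.), acetone, rt, dark
Reagents that add atoms: N-iodosuccinimide, O=C1CCC(=O)N1I
Why: AgNO3-catalysed electrophilic iodination of a terminal alkyne with NIS, which in the absence of acid should be much faster than iodination of ring A.

Step 6
Reactants: 7 (S)-4-iodobut-3-yn-2-yl 3-methoxy-4-(triisopropylsilyloxy)benzyl ether
Product: 8 (S,Z)-4-iodobut-3-en-2-yl 3-methoxy-4-(triisopropylsilyloxy)benzyl ether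
Conditions: 2-nitrobenzenesulfonyl hydrazide, Et3N, THF/i-PrOH, rt
Reagents that add atoms: none
Why: Diimide reduction, whose concerted syn transfer of two hydrogens to the iodoalkyne fixes the Z geometry without touching the C–I bond, the benzyl ether or the stereocentre.

Step 7
Reactants: 9 syringaldehyde (4-hydroxy-3,5-dimethoxybenzaldehyde)
Product: 11 2,6-dimethoxybenzene-1,4-diol, via aryl formate 10 (not isolated)
Conditions: aq H2O2, aq NaOH, Ar, 0 °C to rt; then aq HCl
Reagents that add atoms: hydrogen peroxide, OO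
Why: Dakin oxidation, in which hydroperoxide adds to the aldehyde of the para-hydroxybenzaldehyde, the aryl group migrates to oxygen and the formate 10 is saponified in the same flask, air being excluded because 11 is easily oxidised to the quinone.

Step 8
Reactants: 11 2,6-dimethoxybenzene-1,4-diol
Product: 12 2,6-dimethoxy-4-(triisopropylsilyloxy)phenol
Conditions: TIPSCl (1.0 equiv), imidazole, DMF, 0 °C, Ar
Reagents that add atoms: TIPSCl, CC(C)[Si](Cl)(C(C)C)C(C)C
Why: Site-selective O-silylation, since O4 lies between two ring hydrogens and is the more acidic hydroxyl whereas O1 is flanked and hydrogen-bonded by two methoxy groups, so that one equivalent of the bulky chlorosilane should take O4 only.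

Step 9
Reactants: 8 (S,Z)-4-iodobut-3-en-2-yl 3-methoxy-4-(triisopropylsilyloxy)benzyl ether; 12 2,6-dimethoxy-4-(triisopropylsilyloxy)phenol
Product: 13 (S,Z)-4-[2,6-dimethoxy-4-(triisopropylsilyloxy)phenoxy]but-3-en-2-yl 3-methoxy-4-(triisopropylsilyloxy)benzyl ether
Conditions: CuI (cat.), N,N-dimethylglycine hydrochloride (cat.), Cs2CO3, 1,4-dioxane, 60 °C, Ar
Reagents that add atoms: none
Why: Ullmann-type CuI-catalysed C–O coupling of a vinyl iodide with a phenol, a reaction known to retain alkene geometry, so that the Z-enol ether is formed and the allylic stereocentre, which takes no part, stays S.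

Step 10
Reactants: 13 (S,Z)-4-[2,6-dimethoxy-4-(triisopropylsilyloxy)phenoxy]but-3-en-2-yl 3-methoxy-4-(triisopropylsilyloxy)benzyl ether
Product: 16 (1S,2S,3E)-1-[3-methoxy-4-(triisopropylsilyloxy)phenyl]-2-[2,6-dimethoxy-4-(triisopropylsilyloxy)phenoxy]pent-3-en-1-ol, via benzylic organolithium 14 (not isolated), via lithium alkoxide 15 (not isolated)
Conditions: n-BuLi, THF, −78 °C; then AcOH, −78 °C
Reagents that add atoms: none
Why: n-BuLi removes a benzylic hydrogen of 13, the only C–H activated by both an arene and an ether oxygen, and the carbanion of 14 bonds to C8 through a five-membered envelope transition state while the allylic C–O bond breaks on the same face of the allyl unit, so that O7 appears as the alkoxide 15; no ring is closed. The closest known reaction type is the [2,3]-Wittig rearrangement of benzyl sec-allyl ethers with 1,3-chirality transfer, which is also known for allyl units whose migration terminus is an enol ether carbon. C8 is controlled by the (S)-carbinol carbon: allylic 1,3-strain with the cis aryloxy group turns its hydrogen inward and its methyl outward, which leaves only the Re face of C8 under the carbanion, gives 8S and makes the new alkene E. C7 is controlled by ring A taking the exo position of the envelope, away from the hydrogen on the central allyl carbon, which for a Z-alkene means the syn (threo) pair and hence 7S. The step needs benzylic rather than vinylic, allylic or ring metalation and a [2,3] rather than a [1,2] shift, and the tertiary electron-rich allylic C–H, the TIPS groups crowding the ring positions and the temperature of −78 °C all work in that direction. Quenching with acetic acid in the cold keeps 15 from attacking the aryl silyl ethers on warming.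

Step 11
Reactants: 16 (1S,2S,3E)-1-[3-methoxy-4-(triisopropylsilyloxy)phenyl]-2-[2,6-dimethoxy-4-(triisopropylsilyloxy)phenoxy]pent-3-en-1-ol
Product: 18 (2R,3S)-2-[2,6-dimethoxy-4-(triisopropylsilyloxy)phenoxy]-3-hydroxy-3-[3-methoxy-4-(triisopropylsilyloxy)phenyl]propanal, via 9,10-diol 17 (not isolated)
Conditions: OsO4 (cat.), NaIO4, 2,6-lutidine, 1,4-dioxane/H2O, rt
Reagents that add atoms: OsO4, O=[Os](=O)(=O)=O; NaIO4 (terminal oxygen source), [Na+].[O-]I(=O)(=O)=O
Why: Lemieux–Johnson cleavage, in which OsO4 dihydroxylates the only alkene to 17 and NaIO4 cleaves its C9–C10 glycol (O7 and O9 are 1,3-related and are not cleaved), while 2,6-lutidine keeps the medium near neutral so that C8 next to the new aldehyde is not epimerised (its descriptor becomes R only because CHO outranks C7).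

Step 12
Reactants: 18 (2R,3S)-2-[2,6-dimethoxy-4-(triisopropylsilyloxy)phenoxy]-3-hydroxy-3-[3-methoxy-4-(triisopropylsilyloxy)phenyl]propanal
Product: 19 (1S,2S)-1-[3-methoxy-4-(triisopropylsilyloxy)phenyl]-2-[2,6-dimethoxy-4-(triisopropylsilyloxy)phenoxy]propane-1,3-diol
Conditions: NaBH4, THF/MeOH, 0 °C (crude 18 used at once)
Reagents that add atoms: none
Why: Borohydride reduction of the crude aldehyde at 0 °C, fast enough to outrun enolisation or retro-aldol cleavage, creates the C9 hydroxymethyl group and leaves C7 and C8 unchanged.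

Step 13
Reactants: 19 (1S,2S)-1-[3-methoxy-4-(triisopropylsilyloxy)phenyl]-2-[2,6-dimethoxy-4-(triisopropylsilyloxy)phenoxy]propane-1,3-diol
Product: 20 (1S,2S)-1-(4-hydroxy-3-methoxyphenyl)-2-(4-hydroxy-2,6-dimethoxyphenoxy)propane-1,3-diol (CID53356207)
Conditions: Bu4NF, AcOH, THF, 0 °C
Reagents that add atoms: none
Why: Fluoride-induced cleavage of both aryl silyl ethers, buffered with acetic acid so that the liberated para-hydroxybenzyl alcohol is never exposed to base and C7 is not scrambled by way of a quinone methide.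

Compound list
1 | vanillin | COc1cc(C=O)ccc1O | starting material
2 | 3-methoxy-4-(triisopropylsilyloxy)benzaldehyde | COc1cc(C=O)ccc1O[Si](C(C)C)(C(C)C)C(C)C | intermediate
3 | [3-methoxy-4-(triisopropylsilyloxy)phenyl]methanol | COc1cc(CO)ccc1O[Si](C(C)C)(C(C)C)C(C)C | intermediate
4 | 3-methoxy-4-(triisopropylsilyloxy)benzyl 2,2,2-trichloroacetimidate | COc1cc(COC(=N)C(Cl)(Cl)Cl)ccc1O[Si](C(C)C)(C(C)C)C(C)C | intermediate
5 | (S)-but-3-yn-2-ol | C[C@H](O)C#C | starting material
6 | (S)-but-3-yn-2-yl 3-methoxy-4-(triisopropylsilyloxy)benzyl ether | COc1cc(CO[C@@H](C)C#C)ccc1O[Si](C(C)C)(C(C)C)C(C)C | intermediate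
7 | (S)-4-iodobut-3-yn-2-yl 3-methoxy-4-(triisopropylsilyloxy)benzyl ether | COc1cc(CO[C@@H](C)C#CI)ccc1O[Si](C(C)C)(C(C)C)C(C)C | intermediate
8 | (S,Z)-4-iodobut-3-en-2-yl 3-methoxy-4-(triisopropylsilyloxy)benzyl ether | COc1cc(CO[C@@H](C)/C=C\I)ccc1O[Si](C(C)C)(C(C)C)C(C)C | intermediate
9 | syringaldehyde | COc1cc(C=O)cc(OC)c1O | starting material
10 | 4-hydroxy-3,5-dimethoxyphenyl formate (formed and saponified in the flask) | COc1cc(OC=O)cc(OC)c1O | intermediate
11 | 2,6-dimethoxybenzene-1,4-diol | COc1cc(O)cc(OC)c1O | intermediate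
12 | 2,6-dimethoxy-4-(triisopropylsilyloxy)phenol | COc1cc(O[Si](C(C)C)(C(C)C)C(C)C)cc(OC)c1O | intermediate
13 | (S,Z)-4-[2,6-dimethoxy-4-(triisopropylsilyloxy)phenoxy]but-3-en-2-yl 3-methoxy-4-(triisopropylsilyloxy)benzyl ether | COc1cc(CO[C@@H](C)/C=C\Oc2c(OC)cc(O[Si](C(C)C)(C(C)C)C(C)C)cc2OC)ccc1O[Si](C(C)C)(C(C)C)C(C)C | intermediate
14 | 13 lithiated at the benzylic carbon C7 (configurationally labile at C7) | COc1cc(C([Li])O[C@@H](C)/C=C\Oc2c(OC)cc(O[Si](C(C)C)(C(C)C)C(C)C)cc2OC)ccc1O[Si](C(C)C)(C(C)C)C(C)C | intermediate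
15 | lithium (7S,8S)-alkoxide of 16 | COc1cc([C@H](O[Li])[C@H](/C=C/C)Oc2c(OC)cc(O[Si](C(C)C)(C(C)C)C(C)C)cc2OC)ccc1O[Si](C(C)C)(C(C)C)C(C)C | intermediate
16 | (1S,2S,3E)-1-[3-methoxy-4-(triisopropylsilyloxy)phenyl]-2-[2,6-dimethoxy-4-(triisopropylsilyloxy)phenoxy]pent-3-en-1-ol | COc1cc([C@H](O)[C@H](/C=C/C)Oc2c(OC)cc(O[Si](C(C)C)(C(C)C)C(C)C)cc2OC)ccc1O[Si](C(C)C)(C(C)C)C(C)C | intermediate
17 | 9,10-diol from syn-dihydroxylation of 16 (C7 and C8 as in 16, mixture at the two new carbinol carbons) | COc1cc([C@H](O)[C@H](C(O)C(C)O)Oc2c(OC)cc(O[Si](C(C)C)(C(C)C)C(C)C)cc2OC)ccc1O[Si](C(C)C)(C(C)C)C(C)C | intermediate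
18 | (2R,3S)-2-[2,6-dimethoxy-4-(triisopropylsilyloxy)phenoxy]-3-hydroxy-3-[3-methoxy-4-(triisopropylsilyloxy)phenyl]propanal | COc1cc([C@H](O)[C@H](C=O)Oc2c(OC)cc(O[Si](C(C)C)(C(C)C)C(C)C)cc2OC)ccc1O[Si](C(C)C)(C(C)C)C(C)C | intermediate
19 | (1S,2S)-1-[3-methoxy-4-(triisopropylsilyloxy)phenyl]-2-[2,6-dimethoxy-4-(triisopropylsilyloxy)phenoxy]propane-1,3-diol | COc1cc([C@H](O)[C@H](CO)Oc2c(OC)cc(O[Si](C(C)C)(C(C)C)C(C)C)cc2OC)ccc1O[Si](C(C)C)(C(C)C)C(C)C | intermediate
20 | (1S,2S)-1-(4-hydroxy-3-methoxyphenyl)-2-(4-hydroxy-2,6-dimethoxyphenoxy)propane-1,3-diol | COc1cc([C@H](O)[C@H](CO)Oc2c(OC)cc(O)cc2OC)ccc1O | target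

Total step count: 13.
Longest linear sequence: 11 steps (vanillin 1 to 20 through steps 1–6 and 9–13).

Steps most likely to fail

Step 10.
- What may go wrong: metalation at a wrong site (the vinylic C–H next to oxygen, or a ring C–H between two oxygen substituents), loss of aryloxide by elimination, a [1,2] shift if the reaction has to be warmed, or a weak exo/endo preference that erodes the syn selectivity.
- Fallback: it sets out from phenol 12 and aldehyde 2 and comes back at diol 19. Phenol 12 would be O-alkylated with commercial (R)-4-benzyl-3-(chloroacetyl)oxazolidin-2-one (K2CO3, NaI cat., acetone) to the aryloxyacetyl imide F1. An Evans syn-aldol addition of F1 to 2 (Bu2BOTf, Et3N, CH2Cl2, −78 to 0 °C) forms the same C7–C8 bond under auxiliary control through a Zimmerman–Traxler chair and should give the syn-aldol imide F2. LiBH4 in THF with a little MeOH then removes the auxiliary reductively and gives 19 directly, so steps 11 and 12 are not needed.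

Step 9.
- What may go wrong: slow C–O bond formation at the di-ortho-substituted phenoxide, carbonate-induced dehydroiodination of the cis-iodide, silyl transfer between phenoxides, or partial Z to E isomerisation.
- Fallback: it sets out from phenol 12 (ring A is drawn from alcohol 3) and comes back at 13. The O–C8 bond is made by addition–elimination instead of cross-coupling, and the Z geometry by semihydrogenation.
 - Phenol 12 with KH and trichloroethylene in THF gives the dichlorovinyl ether F3.
 - Excess n-BuLi (Et2O, −78 to −40 °C) followed by acetaldehyde turns F3, by elimination, chlorine–lithium exchange and carbonyl addition, into the racemic propargylic alcohol F4.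
 - Kinetic resolution with immobilised Candida antarctica lipase B and vinyl acetate leaves the (S)-alcohol F5 and converts its antipode into the (R)-acetate F6, which is separated.
 - Alcohol 3 with PBr3 gives the benzyl bromide F7, which alkylates the sodium alkoxide of F5 (NaH, THF, 0 °C) to the alkynyl ether F8.
 - Lindlar semihydrogenation (H2, Pd on CaCO3 poisoned with Pb(OAc)2, quinoline) then gives 13.

Step 11.
- What may go wrong: epimerisation at C8 or retro-aldol fragmentation while the β-hydroxy-α-aryloxy aldehyde is handled, or oxidative damage to the electron-rich rings during a slow cleavage.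
- Fallback: it sets out from 16 and comes back at 20. O7 is first capped (TESCl, imidazole, CH2Cl2) to give the triethylsilyl ether F9, which closes the retro-aldol channel. Ozonolysis in CH2Cl2/MeOH at −78 °C, run to the end-point of an azo dye indicator so that the arenes are spared, is followed by NaBH4 in the same flask. No free aldehyde is handled, and the primary alcohol F10 should result. Bu4NF/AcOH in THF then removes all three silyl groups to give 20.

Further compounds
F1 | step 10 | (R)-4-benzyl-3-{2-[2,6-dimethoxy-4-(triisopropylsilyloxy)phenoxy]acetyl}oxazolidin-2-one | COc1cc(O[Si](C(C)C)(C(C)C)C(C)C)cc(OC)c1OCC(=O)N1[C@H](Cc2ccccc2)COC1=O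
F2 | step 10 | (R)-4-benzyl-3-{(2R,3S)-2-[2,6-dimethoxy-4-(triisopropylsilyloxy)phenoxy]-3-hydroxy-3-[3-methoxy-4-(triisopropylsilyloxy)phenyl]propanoyl}oxazolidin-2-one | COc1cc([C@H](O)[C@H](C(=O)N2[C@H](Cc3ccccc3)COC2=O)Oc2c(OC)cc(O[Si](C(C)C)(C(C)C)C(C)C)cc2OC)ccc1O[Si](C(C)C)(C(C)C)C(C)C
F3 | step 9 | 2-[(E)-1,2-dichloroethenyloxy]-1,3-dimethoxy-5-(triisopropylsilyloxy)benzene | Cl/C=C(/Cl)Oc1c(OC)cc(O[Si](C(C)C)(C(C)C)C(C)C)cc1OC
F4 | step 9 | rac-4-[2,6-dimethoxy-4-(triisopropylsilyloxy)phenoxy]but-3-yn-2-ol | CC(O)C#COc1c(OC)cc(O[Si](C(C)C)(C(C)C)C(C)C)cc1OC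
F5 | step 9 | (S)-4-[2,6-dimethoxy-4-(triisopropylsilyloxy)phenoxy]but-3-yn-2-ol | C[C@H](O)C#COc1c(OC)cc(O[Si](C(C)C)(C(C)C)C(C)C)cc1OC
F6 | step 9 | (R)-4-[2,6-dimethoxy-4-(triisopropylsilyloxy)phenoxy]but-3-yn-2-yl acetate | C[C@@H](OC(C)=O)C#COc1c(OC)cc(O[Si](C(C)C)(C(C)C)C(C)C)cc1OC
F7 | step 9 | 3-methoxy-4-(triisopropylsilyloxy)benzyl bromide | COc1cc(CBr)ccc1O[Si](C(C)C)(C(C)C)C(C)C
F8 | step 9 | (S)-4-[2,6-dimethoxy-4-(triisopropylsilyloxy)phenoxy]but-3-yn-2-yl 3-methoxy-4-(triisopropylsilyloxy)benzyl ether | COc1cc(CO[C@@H](C)C#COc2c(OC)cc(O[Si](C(C)C)(C(C)C)C(C)C)cc2OC)ccc1O[Si](C(C)C)(C(C)C)C(C)C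
F9 | step 11 | O7-triethylsilyl ether of 16 | COc1cc([C@H](O[Si](CC)(CC)CC)[C@H](/C=C/C)Oc2c(OC)cc(O[Si](C(C)C)(C(C)C)C(C)C)cc2OC)ccc1O[Si](C(C)C)(C(C)C)C(C)C
F10 | step 11 | O7-triethylsilyl ether of 19 (free C9 alcohol) | COc1cc([C@H](O[Si](CC)(CC)CC)[C@H](CO)Oc2c(OC)cc(O[Si](C(C)C)(C(C)C)C(C)C)cc2OC)ccc1O[Si](C(C)C)(C(C)C)C(C)C
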